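Each benzene ring (rings A and B are identical) is cut at C3–C4 and C5–C6. The brominated four-carbon run C6–C1–C2–C3 (Br, CH2, Br, Br) is the diene of a 3-alkyl-2,4,5-tribromothiophene 1,1-dioxide, and the catechol pair C4–C5 arrives as the C=C of vinylene carbonate. In one operation a twofold Diels–Alder addition with loss of SO2 builds both carbocycles, four C–C bonds and all four oxygens on an ethane-bridged bis(thiophene dioxide). That precursor is made by coupling 3-thenyl bromide first, then brominating all six ring positions and oxidizing both sulfurs. Dehydrogenation and carbonate hydrolysis finish the synthesis.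

Key step: step 4

Assumption: 3-(bromomethyl)thiophene is bought as such (it is otherwise one NBS bromination from 3-methylthiophene), and 10 is expected as a mixture of meso and racemic diastereomers (meso form drawn), which is harmless because step 5 removes every stereocentre.

Step 1
Reactants: 1 3-(bromomethyl)thiophene (2 equiv)
Product: 3 1,2-di(thiophen-3-yl)ethane, via (thiophen-3-ylmethyl)magnesium bromide 2 (not isolated)
Conditions: Mg (0.55 equiv), THF, 0 °C → rt; then Li2CuCl4 (2 mol %), rt
Reagents that add atoms: none
Why: Wurtz-type homocoupling, in which the Grignard reagent 2 formed from half of the bromide alkylates the other half (copper-catalysed Kochi alkyl–alkyl coupling), should be clean here because no other carbon–halogen bond is yet present to compete.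

Step 2
Reactants: 3 1,2-di(thiophen-3-yl)ethane
Product: 4 1,2-bis(2,4,5-tribromothiophen-3-yl)ethane
Conditions: Br2 (7 equiv), CHCl3/AcOH, 0 → 60 °C, dark
Reagents that add atoms: bromine, BrBr
Why: Exhaustive electrophilic aromatic bromination should substitute both α-positions and then the remaining β-position of each 3-alkylthiophene ring, while ionic conditions in the dark leave the CH2CH2 bridge untouched.

Step 3
Reactants: 4 1,2-bis(2,4,5-tribromothiophen-3-yl)ethane
Product: 5 1,2-bis(2,4,5-tribromo-1,1-dioxidothiophen-3-yl)ethane
Conditions: H2O2·urea (12 equiv), (CF3CO)2O (12 equiv), MeCN/CH2Cl2, 0 °C → rt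
Reagents that add atoms: trifluoroperacetic acid, OOC(=O)C(F)(F)F, made in the flask from urea–hydrogen peroxide, NC(N)=O.OO, and trifluoroacetic anhydride, O=C(OC(=O)C(F)(F)F)C(F)(F)F
Why: Electrophilic S-oxidation with trifluoroperacetic acid, the peracid used for halogen-deactivated thiophenes, should take each sulfur through the sulfoxide to the sulfone, and the fully substituted dioxide rings cannot dimerize.

Step 4
Reactants: 5 1,2-bis(2,4,5-tribromo-1,1-dioxidothiophen-3-yl)ethane; 6 vinylene carbonate
Product: 10 1,2-bis[cis-4,6,7-tribromo-2-oxo-3a,7a-dihydro-1,3-benzodioxol-5-yl]ethane, via sulfone-bridged monoadduct 7 (not isolated), via half-annulated diene 8 (not isolated), via sulfone-bridged second adduct 9 (not isolated)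
Conditions: 6 (8 equiv), BHT (cat.), PhMe, 100–110 °C, N2 sweep
Reagents that add atoms: vinylene carbonate (6), O=C1OC=CO1
Why: Each non-aromatic, electron-poor thiophene 1,1-dioxide ring of 5 reacts through its C2=C3–C4=C5 diene with the enol-carbonate C=C of 6 in a concerted, suprafacial Diels–Alder addition of inverse electron demand, and the strained 7-thiabicyclo[2.2.1]hept-2-ene 7,7-dioxide so formed (7, later 9) expels SO2 at once in a thermally allowed cheletropic step to leave a cyclohexa-1,3-diene. The closest known reaction type is the cycloaddition of tetrahalothiophene 1,1-dioxides to alkenes with loss of SO2, which gives 1,2,3,4-tetrahalocyclohexa-1,3-dienes. Each of the two six-membered carbocycles closes by an intermolecular (4+2) annulation that forms both of its new C–C bonds (C3–C4 and C5–C6 in target numbering) in one event, after which the one-atom sulfur bridge is excised. The two new stereocentres of each ring, C3a and C7a, should come out cis because the oxygens are held cis in the five-membered dienophile and add to one face of the diene; the endo or exo sense vanishes with the SO2 bridge and the relation between the two remote rings is left open, which does not matter because step 5 removes all four centres. The step needs exactly one addition per diene unit and survival of both C–O bonds and all C–Br bonds. The first is secured by the product diene, which has lost the activating sulfone and is fully substituted at its four sp2 carbons, and the second by the symmetric dienophile (no regiochemistry to control) and by base-free, neutral conditions with SO2 swept out and BHT present, so that neither carbonate nor HBr is eliminated and 6 does not polymerize.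

Step 5
Reactants: 10 1,2-bis[cis-4,6,7-tribromo-2-oxo-3a,7a-dihydro-1,3-benzodioxol-5-yl]ethane
Product: 11 1,2-bis(4,6,7-tribromo-2-oxo-1,3-benzodioxol-5-yl)ethane
Conditions: DDQ (2.5 equiv), PhCl, 90 °C
Reagents that add atoms: none
Why: Quinone dehydrogenation (hydride abstraction by DDQ from the oxygen-bearing, diene-conjugated C3a–H, then loss of the C7a proton) is driven by aromatization and, being neutral and non-nucleophilic, should leave the carbonates and C–Br bonds in place while erasing all four stereocentres.

Step 6
Reactants: 11 1,2-bis(4,6,7-tribromo-2-oxo-1,3-benzodioxol-5-yl)ethane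
Product: 12 1,2-bis(2,3,6-tribromo-4,5-dihydroxyphenyl)ethane (3,4,6-tribromo-5-[2-(2,3,6-tribromo-4,5-dihydroxyphenyl)ethyl]benzene-1,2-diol)
Conditions: THF/H2O (3:1, degassed), HCl (cat.), 50 °C, Ar
Reagents that add atoms: none
Why: Acyl–oxygen hydrolysis of the strained, activated diaryl cyclic carbonates with irreversible loss of CO2 keeps both aryl–oxygen bonds, and the acidic, oxygen-free medium should protect the bromocatechol rings from oxidation to quinones.

Compound list
1 | 3-(bromomethyl)thiophene | BrCc1ccsc1 | starting material
2 | (thiophen-3-ylmethyl)magnesium bromide | Br[Mg]Cc1ccsc1 | intermediate (not isolated)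
3 | 1,2-di(thiophen-3-yl)ethane | C(Cc1ccsc1)c1ccsc1 | intermediate
4 | 1,2-bis(2,4,5-tribromothiophen-3-yl)ethane | Brc1sc(Br)c(Br)c1CCc1c(Br)sc(Br)c1Br | intermediate
5 | 1,2-bis(2,4,5-tribromo-1,1-dioxidothiophen-3-yl)ethane | O=S1(=O)C(Br)=C(CCC2=C(Br)S(=O)(=O)C(Br)=C2Br)C(Br)=C1Br | intermediate
6 | vinylene carbonate (1,3-dioxol-2-one) | O=C1OC=CO1 | starting material
7 | sulfone-bridged monoadduct: one ring of 5 as the cycloadduct with 6 (cis-fused carbonate on a tribromo-7-thiabicyclo[2.2.1]hept-2-ene 7,7-dioxide, drawn endo, one enantiomer), other ring unchanged | O=C1O[C@H]2[C@@H](O1)[C@@]1(Br)C(Br)=C(CCC3=C(Br)S(=O)(=O)C(Br)=C3Br)[C@]2(Br)S1(=O)=O | intermediate (not isolated)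
8 | half-annulated diene: one cis-4,6,7-tribromo-3a,7a-dihydro-1,3-benzodioxol-2-one ring, one tribromothiophene dioxide ring | O=C1O[C@@H]2C(Br)=C(CCC3=C(Br)S(=O)(=O)C(Br)=C3Br)C(Br)=C(Br)[C@@H]2O1 | intermediate (not isolated)
9 | sulfone-bridged second adduct: dihydrobenzodioxolone ring at one end, endo sulfone-bridged carbonate cycloadduct at the other | O=C1O[C@@H]2C(Br)=C(CCC3=C(Br)[C@@]4(Br)[C@H]5OC(=O)O[C@H]5[C@]3(Br)S4(=O)=O)C(Br)=C(Br)[C@@H]2O1 | intermediate (not isolated)
10 | 1,2-bis[cis-4,6,7-tribromo-2-oxo-3a,7a-dihydro-1,3-benzodioxol-5-yl]ethane (cis ring fusions; meso diastereomer drawn) | O=C1O[C@@H]2C(Br)=C(CCC3=C(Br)[C@@H]4OC(=O)O[C@@H]4C(Br)=C3Br)C(Br)=C(Br)[C@@H]2O1 | intermediate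
11 | 1,2-bis(4,6,7-tribromo-2-oxo-1,3-benzodioxol-5-yl)ethane | O=C1Oc2c(O1)c(Br)c(CCc3c(Br)c4OC(=O)Oc4c(Br)c3Br)c(Br)c2Br | intermediate
12 | 1,2-bis(2,3,6-tribromo-4,5-dihydroxyphenyl)ethane | Oc1c(O)c(Br)c(CCc2c(Br)c(O)c(O)c(Br)c2Br)c(Br)c1Br | target

Total step count: 6. Longest linear sequence: 6 steps (1 → 12); vinylene carbonate 6 enters at step 4.

Steps most likely to fail

Step 4. The cycloaddition may be too slow with the only weakly electron-rich enol carbonate, so that polymerization of the dienophile or decomposition of the dioxide takes over. The primary diene may also aromatize in the hot mixture with loss of CO2 and one ring oxygen. The fallback sets out again from 5 and uses the electron-richer, elimination-resistant enediol diether 2,3-dihydro-1,4-dioxine (purchased, C1COC=CO1; 6 equiv, PhMe, 60–80 °C). The same Diels–Alder/SO2-loss sequence should give 1,2-bis(cis-5,7,8-tribromo-2,3,4a,8a-tetrahydro-1,4-benzodioxin-6-yl)ethane F1. DDQ (PhMe, 80 °C) should aromatize it to 1,2-bis(5,7,8-tribromo-2,3-dihydro-1,4-benzodioxin-6-yl)ethane F2. BBr3 (CH2Cl2, −78 °C → rt, then H2O) cleaves both ethylene bridges as 1,2-dibromoethane, and the route is rejoined at target 12.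

Step 5. Hydride abstraction from the bromine-laden, electron-poor diene may be so slow that, at the temperature it then demands, thermal loss of CO2 and one oxygen overtakes dehydrogenation. The fallback sets out from 10 and replaces hydride transfer by a radical chain: NBS (2.1 equiv), AIBN (cat.), PhCF3, 80 °C (Wohl–Ziegler conditions). A bromine atom abstracts the weak C3a–H, whose polar demands are different from those of hydride loss, and the resulting cyclohexadienyl radical gives up its second ring hydrogen to bromine, forming the arene and HBr. This comes back to the route at 11 and makes no compound outside the list (F0).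

Step 3. Oxygen transfer to the strongly deactivated, poorly soluble hexabromide may stall at partly oxidized stages, which are prone to dimerize. The fallback carries one bromine less per ring through oxidation and cycloaddition and adds it last. It sets out from 3 and returns at 12:
- NBS (4.1 equiv, DMF, 0 °C → rt) should give 1,2-bis(2,5-dibromothiophen-3-yl)ethane F3.
- Trifluoroperacetic acid as in step 3 should oxidize this less deactivated, more soluble substrate to 1,2-bis(2,5-dibromo-1,1-dioxidothiophen-3-yl)ethane F4, a member of the known class of 2,5-dibromo-3-alkylthiophene dioxides.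
- Vinylene carbonate 6 under the conditions of step 4 should give 1,2-bis(cis-4,7-dibromo-2-oxo-3a,7a-dihydro-1,3-benzodioxol-5-yl)ethane F5.
- DDQ should give 1,2-bis(4,7-dibromo-2-oxo-1,3-benzodioxol-5-yl)ethane F6.
- Hydrolysis as in step 6 should give 1,2-bis(2,5-dibromo-3,4-dihydroxyphenyl)ethane F7.
- Br2 (2.1 equiv, AcOH, rt) should then brominate the single free position of each ring, which lies para to a hydroxyl, to give 12.

Further compounds
F1 | step 4 | 1,2-bis(cis-5,7,8-tribromo-2,3,4a,8a-tetrahydro-1,4-benzodioxin-6-yl)ethane | C1CO[C@@H]2C(Br)=C(CCC3=C(Br)[C@@H]4OCCO[C@@H]4C(Br)=C3Br)C(Br)=C(Br)[C@@H]2O1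
F2 | step 4 | 1,2-bis(5,7,8-tribromo-2,3-dihydro-1,4-benzodioxin-6-yl)ethane | C1COc2c(O1)c(Br)c(CCc3c(Br)c4OCCOc4c(Br)c3Br)c(Br)c2Br
F0 | step 5 | none | none
F3 | step 3 | 1,2-bis(2,5-dibromothiophen-3-yl)ethane | Brc1cc(CCc2cc(Br)sc2Br)c(Br)s1
F4 | step 3 | 1,2-bis(2,5-dibromo-1,1-dioxidothiophen-3-yl)ethane | O=S1(=O)C(Br)=CC(CCC2=C(Br)S(=O)(=O)C(Br)=C2)=C1Br
F5 | step 3 | 1,2-bis(cis-4,7-dibromo-2-oxo-3a,7a-dihydro-1,3-benzodioxol-5-yl)ethane | O=C1O[C@@H]2C(Br)=C(CCC3=C(Br)[C@@H]4OC(=O)O[C@@H]4C(Br)=C3)C=C(Br)[C@@H]2O1
F6 | step 3 | 1,2-bis(4,7-dibromo-2-oxo-1,3-benzodioxol-5-yl)ethane | O=C1Oc2c(O1)c(Br)c(CCc3c(Br)c4OC(=O)Oc4c(Br)c3)cc2Br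
F7 | step 3 | 1,2-bis(2,5-dibromo-3,4-dihydroxyphenyl)ethane | Oc1c(O)c(Br)c(CCc2cc(Br)c(O)c(O)c2Br)cc1Br
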